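(Readings and results were generated by integration for substances that don't exist, noise included.)

| flask | starting material | gas phase | catalyst | remark | time |
|---|---|---|---|---|---|
| eta | 14 mM | 0.37 mM (held) | 10 µM | run made earlier |  |
| zeta | 22 mM | 0.37 mM (held) | 10 µM | run made earlier |  |
| epsilon | 10 mM | 0.37 mM (held) | 15 µM | run made earlier |  |
| flask | 10 mM | 0.37 mM (held) | 10 µM |  | 50 min |

| run | time / min | target / % | starting material / % |
|---|---|---|---|
| eta | 3.00 | 19.9 | 80.5 |
| eta | 8.00 | 43.0 | 53.6 |
| eta | 25.0 | 51.5 | 27.4 |
| eta | 60.0 | 33.7 | 17.4 |
| zeta | 3.00 | 13.2 | 86.6 |
| zeta | 8.00 | 30.4 | 68.2 |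
| zeta | 25.0 | 50.5 | 30.4 |
| zeta | 60.0 | 35.5 | 18.2 |
| epsilon | 3.00 | 25.2 | 72.6 |
| epsilon | 8.00 | 52.0 | 42.4 |
| epsilon | 25.0 | 51.6 | 25.7 |
| epsilon | 60.0 | 33.7 | 16.2 |

(standard deviation of a reading: 0.5 percentage points)

- at the start none of the gas phase is in solution

1. time, not beyond 50 min, at which the flask holds most target
2. the amount of target, in percent of the starting material charged, at that time

At early times the ledger of starting material, the limiting reagent, has two entries: at 3.00 min the eta run reads 80.5% unreacted and 19.9% as target, and the two close on the charge within the scatter. Later a third entry opens, the lost part, which is whatever the two no longer account for. The epsilon run, charged like the flask with 10 mM, reads 5.60% lost at 8.00 min and 22.7% at 25.0 min. The last readings of the eta, zeta and epsilon runs, at 60.0 min, then divide what is not lost: target holds 66.5% of starting material plus target, a reading called here the equilibrium share. Carried back to earlier times as an assumption, this share closes the books with target equal to the share of the charge minus the lost part, and the lost part is the correction to reckon.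

Reckoned here as an estimate, at the forecast's time of 14 min, interpolation in the epsilon run puts the lost part at 11.6%, and the share read at 60.0 min then gives an estimate of 58.8% target for the flask. The forecast is lower: 56% at 14 min, with a drain it calls “the same in all runs whatever the catalyst or concentration”.

The flask reaches 57.8% at 12.8 min, within the tolerance of the forecast.

    gas phase ⇌ dissolved gas, rate k1*(csat - [dissolved gas]) (kL = 2.75 min⁻¹)
    starting material + dissolved gas + catalyst ⇌ catalyst + target (K = 5900 L mol⁻¹, k = 3.86 × 10⁷ L² mol⁻² s⁻¹)
    2 dissolved gas → self-condensation product (k = 298 L mol⁻¹ min⁻¹)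
    starting material + dissolved gas → uncatalysed product (k = 113 L mol⁻¹ min⁻¹)

The reverse step, target returning to starting material and dissolved gas, has the largest single effect on the peak: without it the highest target is 99.5% instead of 57.8% . At the best time the flask has 10.2% as uncatalysed product, so the equilibrium share, read at 60.0 min, gives 59.7% against the 57.8% found, and target in the flask then holds 64.3% of starting material plus target. The neighbour charged with 25 mM has 38.4% as uncatalysed product at 50.0 min, so the share gives 41.0%, and that neighbour holds 40.4% target.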